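**Retrosynthetic overview**
- The target is reached by Lewis-acid deprotection of 2',5'-diisopropoxy-5,6,7,8-tetramethoxyflavone, which removes both isopropyl ethers and the peri 5-O-methyl group.
- Ring C is the only ring built (rings A and B are bought as arenes). It is opened at C4–C4a: intramolecular Friedel–Crafts acylation of a (Z)-3-aryl-3-aryloxyacrylic acid.
- The strategy rests on ring A: it comes from 2,3,4,5-tetramethoxyphenol, whose C6 is the only unsubstituted ring carbon. C6 lies ortho to the phenol oxygen (future O1), ortho and para to methoxy groups, and becomes C4a, so the acyl carbon can close at one site only.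
- The acid comes from conjugate addition of this phenol (forming O1–C2) to methyl 3-(2,5-diisopropoxyphenyl)propiolate, then saponification.
- The phenol comes from 1,2,3,4-tetramethoxybenzene (formylation, Baeyer–Villiger). The ynoate comes from 2,5-dihydroxybenzaldehyde (isopropylation, Corey–Fuchs homologation, carboxylation).

Key step: step 8

Remark on the chemistry: the conjugate addition in step 6 is drawn as giving the Z alkene (anti addition). Any E isomer formed is assumed to be carried unseparated through steps 7 and 8.

**Step 1**
Reactants: 1 1,2,3,4-tetramethoxybenzene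
Product: 2 2,3,4,5-tetramethoxybenzaldehyde
Conditions: Cl2CHOMe, TiCl4, CH2Cl2, 0 °C; then ice–water
Reagents that add atoms: dichloromethyl methyl ether, COC(Cl)Cl; water, O
Why: Rieche formylation; the two free positions are equivalent, each ortho and para to a methoxy group, and the aldehyde formed deactivates the ring against a second formylation.

**Step 2**
Reactants: 2 2,3,4,5-tetramethoxybenzaldehyde
Product: 4 2,3,4,5-tetramethoxyphenol, via aryl formate 3 (not isolated)
Conditions: mCPBA, CH2Cl2, 0 °C to rt; then K2CO3 (cat.), MeOH, rt, under argon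
Reagents that add atoms: mCPBA (3-chloroperoxybenzoic acid), OOC(=O)c1cccc(Cl)c1
Why: Baeyer–Villiger (Dakin-type) oxidation in which the electron-rich aryl group migrates in preference to hydride, followed by mild methanolysis of the labile aryl formate under exclusion of air to protect the oxidisable phenol.

**Step 3**
Reactants: 5 2,5-dihydroxybenzaldehyde; 6 2-bromopropane
Product: 7 2,5-diisopropoxybenzaldehyde
Conditions: K2CO3, DMF, 70 °C
Reagents that add atoms: 2-bromopropane (6), CC(C)Br
Why: Williamson ether synthesis on both phenoxides; an excess of the secondary bromide offsets elimination and warming overcomes the hydrogen-bonded 2-hydroxyl.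

**Step 4**
Reactants: 7 2,5-diisopropoxybenzaldehyde
Product: 8 2-(2,2-dibromoethenyl)-1,4-diisopropoxybenzene
Conditions: CBr4, PPh3, CH2Cl2, 0 °C
Reagents that add atoms: carbon tetrabromide, BrC(Br)(Br)Br
Why: First stage of the Corey–Fuchs homologation; the dibromomethylene ylide formed from CBr4 and PPh3 olefinates the aldehyde in a Wittig reaction that leaves the aryl ethers untouched.

**Step 5**
Reactants: 8 2-(2,2-dibromoethenyl)-1,4-diisopropoxybenzene
Product: 10 methyl 3-(2,5-diisopropoxyphenyl)prop-2-ynoate, via lithium acetylide 9 (not isolated)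
Conditions: n-BuLi (2.2 equiv), THF, −78 °C; then ClCO2Me, −78 °C to rt
Reagents that add atoms: methyl chloroformate, COC(=O)Cl
Why: Second stage of the Corey–Fuchs homologation; bromine–lithium exchange, alpha-elimination with 1,2-shift (Fritsch–Buttenberg–Wiechell rearrangement) and deprotonation give the lithium acetylide, which is C-acylated by the chloroformate.

**Step 6**
Reactants: 4 2,3,4,5-tetramethoxyphenol; 10 methyl 3-(2,5-diisopropoxyphenyl)prop-2-ynoate
Product: 11 methyl (Z)-3-(2,5-diisopropoxyphenyl)-3-(2,3,4,5-tetramethoxyphenoxy)prop-2-enoate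
Conditions: K2CO3, DMF, 90 °C, under argon
Reagents that add atoms: none
Why: Oxa-Michael (conjugate) addition of the phenoxide to the beta carbon of the ynoate, the classical route to 3-aryloxycinnamates; anti protonation of the adduct should place the aryloxy group cis to the ester (Z).

**Step 7**
Reactants: 11 methyl (Z)-3-(2,5-diisopropoxyphenyl)-3-(2,3,4,5-tetramethoxyphenoxy)prop-2-enoate
Product: 12 (Z)-3-(2,5-diisopropoxyphenyl)-3-(2,3,4,5-tetramethoxyphenoxy)prop-2-enoic acid
Conditions: LiOH, THF/MeOH/H2O, rt; then 1 M HCl to pH 3, 0 °C
Reagents that add atoms: lithium hydroxide, [Li+].[OH-]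
Why: Ester saponification; the vinylogous carbonate is a poor acceptor for hydroxide at room temperature, and cold, brief acidification should avoid hydrolysis of the enol ether and decarboxylation.

**Step 8**
Reactants: 12 (Z)-3-(2,5-diisopropoxyphenyl)-3-(2,3,4,5-tetramethoxyphenoxy)prop-2-enoic acid
Product: 14 2',5'-diisopropoxy-5,6,7,8-tetramethoxyflavone, via mixed trifluoroacetic anhydride 13 (not isolated)
Conditions: (CF3CO)2O, CH2Cl2, 0 °C to rt
Reagents that add atoms: none
Why: Acid 12 and (CF3CO)2O give the mixed anhydride 13, whose acyl carbon (or the acylium ion formed by loss of trifluoroacetate) is attacked by C6 of the tetramethoxyphenoxy ring, and loss of a proton from the arenium ion gives the 4-pyranone. The closest known reaction type is the acid-mediated intramolecular Friedel–Crafts acylation of 3-aryloxycinnamic acids to flavones, and (CF3CO)2O is a standard activator for cyclising tethered carboxylic acids onto electron-rich arenes. Ring C closes as a six-membered ring by electrophilic aromatic substitution, the arene carbon adding to the exocyclic acyl C=O (formally 6-exo-trig) to form C4–C4a. No stereocenter is formed. The step needs site selectivity for ring A over C6' of ring B (which would give a five-membered indenone): the attacked carbon is the only unsubstituted position of ring A, it is activated by an ortho methoxy, a para methoxy and the ortho ether oxygen, and the Z geometry holds the acyl group next to ring A and away from ring B. The acid released can equilibrate the push–pull alkene, so any E isomer should funnel into the same flavone, and the mild medium should leave the isopropyl ethers intact.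

**Step 9**
Reactants: 14 2',5'-diisopropoxy-5,6,7,8-tetramethoxyflavone
Product: 15 5,2',5'-trihydroxy-6,7,8-trimethoxyflavone
Conditions: BCl3 (excess), CH2Cl2, −78 °C to 0 °C; then MeOH, H2O, under argon
Reagents that add atoms: none
Why: Lewis-acid ether cleavage; BCl3 removes secondary-alkyl (isopropyl) aryl ethers much faster than methyl ethers, and chelation of boron between the C4 carbonyl and the peri oxygen activates only the 5-O-methyl group among the four, while the hydroquinone ring is kept from air during work-up.

**Compound list**
1 | 1,2,3,4-tetramethoxybenzene | COc1ccc(OC)c(OC)c1OC | starting material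
2 | 2,3,4,5-tetramethoxybenzaldehyde | O=Cc1cc(OC)c(OC)c(OC)c1OC | intermediate
3 | 2,3,4,5-tetramethoxyphenyl formate | O=COc1cc(OC)c(OC)c(OC)c1OC | intermediate (not isolated)
4 | 2,3,4,5-tetramethoxyphenol | Oc1cc(OC)c(OC)c(OC)c1OC | intermediate
5 | 2,5-dihydroxybenzaldehyde | O=Cc1cc(O)ccc1O | starting material
6 | 2-bromopropane | CC(C)Br | starting material
7 | 2,5-diisopropoxybenzaldehyde | O=Cc1cc(OC(C)C)ccc1OC(C)C | intermediate
8 | 2-(2,2-dibromoethenyl)-1,4-diisopropoxybenzene | BrC(Br)=Cc1cc(OC(C)C)ccc1OC(C)C | intermediate
9 | lithium (2,5-diisopropoxyphenyl)acetylide | [Li]C#Cc1cc(OC(C)C)ccc1OC(C)C | intermediate (not isolated)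
10 | methyl 3-(2,5-diisopropoxyphenyl)prop-2-ynoate | COC(=O)C#Cc1cc(OC(C)C)ccc1OC(C)C | intermediate
11 | methyl (Z)-3-(2,5-diisopropoxyphenyl)-3-(2,3,4,5-tetramethoxyphenoxy)prop-2-enoate | COC(=O)/C=C(\Oc1cc(OC)c(OC)c(OC)c1OC)c1cc(OC(C)C)ccc1OC(C)C | intermediate
12 | (Z)-3-(2,5-diisopropoxyphenyl)-3-(2,3,4,5-tetramethoxyphenoxy)prop-2-enoic acid | OC(=O)/C=C(\Oc1cc(OC)c(OC)c(OC)c1OC)c1cc(OC(C)C)ccc1OC(C)C | intermediate
13 | (Z)-3-(2,5-diisopropoxyphenyl)-3-(2,3,4,5-tetramethoxyphenoxy)prop-2-enoic trifluoroacetic anhydride | FC(F)(F)C(=O)OC(=O)/C=C(\Oc1cc(OC)c(OC)c(OC)c1OC)c1cc(OC(C)C)ccc1OC(C)C | intermediate (not isolated)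
14 | 2',5'-diisopropoxy-5,6,7,8-tetramethoxyflavone | COc1c(OC)c(OC)c2c(=O)cc(-c3cc(OC(C)C)ccc3OC(C)C)oc2c1OC | intermediate
15 | 5,2',5'-trihydroxy-6,7,8-trimethoxyflavone | COc1c(OC)c(O)c2c(=O)cc(-c3cc(O)ccc3O)oc2c1OC | target

**Step count**
Total steps: 9. Longest linear sequence: 7 steps (5 → 7 → 8 → 10 → 11 → 12 → 14 → 15; steps 3 to 9). The ring A branch (steps 1 and 2) joins at step 6.

**Steps most likely to fail**

1. Step 8 (key ring closure). The mixed anhydride of a vinylogous carbonate may be too weak an electrophile to acylate ring A. Alternatively, the acid released may protonate the enol ether and cleave the aryloxy group before the ring closes. The fallback abandons the acylation and builds ring C by oxidative cyclisation of a chalcone. It sets out from phenol 4 and aldehyde 7. C-Acetylation of 4 at its only free carbon (AcOH, BF3·OEt2, 80 °C) should give 1-(2-hydroxy-3,4,5,6-tetramethoxyphenyl)ethanone F1. Claisen–Schmidt condensation of this ketone with 7 (KOH, EtOH, rt) should give (E)-3-(2,5-diisopropoxyphenyl)-1-(2-hydroxy-3,4,5,6-tetramethoxyphenyl)prop-2-en-1-one F2. Oxidative cyclisation (I2 cat., DMSO, 120 °C) then closes O1–C2 and dehydrogenates, returning to the route at flavone 14.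

2. Step 6 (phenoxide addition). Conjugate addition to an electron-rich, ortho-substituted arylpropiolate may be sluggish, and prolonged heating may oxidise the phenoxide or erode the alkene geometry. The fallback replaces the uncatalysed addition by a metal-catalysed C–O coupling. It sets out from ynoate 10. Hydroiodination (NaI, AcOH, 70 °C; anti addition) should give methyl (Z)-3-(2,5-diisopropoxyphenyl)-3-iodoprop-2-enoate F3. Ullmann-type coupling of this vinyl iodide with phenol 4 (CuI, N,N-dimethylglycine, Cs2CO3, dioxane, 90 °C), with retention of geometry, returns to the route at ester 11.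

3. Step 9 (global deprotection). Cleavage may stop before the 5-O-methyl group is removed, or, once the boron chelate has formed, continue to the neighbouring 6-O-methyl group. The fallback splits the deprotection into two separately controlled operations. It sets out from flavone 14. Chelation-directed demethylation of the peri methoxy group alone (MgBr2·OEt2, MeCN, 60 °C) should give 5-hydroxy-2',5'-diisopropoxy-6,7,8-trimethoxyflavone F4. Brief treatment with BCl3 in CH2Cl2 at −78 °C, cold enough to spare the methyl ethers, then removes the two isopropyl ethers and returns to the route at target 15.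

**Further compounds**
F1 | step 8 | 1-(2-hydroxy-3,4,5,6-tetramethoxyphenyl)ethanone | CC(=O)c1c(O)c(OC)c(OC)c(OC)c1OC
F2 | step 8 | (E)-3-(2,5-diisopropoxyphenyl)-1-(2-hydroxy-3,4,5,6-tetramethoxyphenyl)prop-2-en-1-one | O=C(/C=C/c1cc(OC(C)C)ccc1OC(C)C)c1c(O)c(OC)c(OC)c(OC)c1OC
F3 | step 6 | methyl (Z)-3-(2,5-diisopropoxyphenyl)-3-iodoprop-2-enoate | COC(=O)/C=C(\I)c1cc(OC(C)C)ccc1OC(C)C
F4 | step 9 | 5-hydroxy-2',5'-diisopropoxy-6,7,8-trimethoxyflavone | COc1c(OC)c(O)c2c(=O)cc(-c3cc(OC(C)C)ccc3OC(C)C)oc2c1OC
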